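**Plan**

- Retrosynthesis: the C9 ester is cut first, then the C8 and C9 oxygens and the C2 alcohol are traced back to a trans-fused 2,9-dione. The skeletal cut is C4–C5, the bond between the tertiary and the quaternary carbon of ring A.
- Feature that allows this cut: O2 lies β to C4, so a cyclopropanol made of C2, C3 and C4 opens to a C4 radical placed 6-endo to C5, the β-carbon of the C9 enone of ring B.
- Forward: ring B is (R)-carvone. MeLi brings C14, carboxylation of the carvone methyl (C1) brings C2, oxidative transposition gives the C9 enone, and Kulinkovich cyclopropanation with n-PrMgBr brings C3, C4 and C15. Ring A closes last.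
- Stereochemistry: C7 comes from carvone and steers C5 and C4 in the ring closure. C10 is not entrusted to the radical step; it is flattened and then set by dissolving-metal reduction of the 1(10)-en-2-one (trans fusion).
- C2 is set by equatorial hydride delivery, C8 by enolate hydroxylation on the open α face, and C9 by dissolving-metal reduction to the equatorial alcohol. The ester is placed on the equatorial O9 through a stannylene acetal.

Key step: step 7

Remark on numbering: eremophilane numbering is used (ring A = C1–C5, C10; ring B = C5–C10; C14 on C5, C15 on C4, isopropenyl C11–C13 on C7), and β is the face that carries C14.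
Remark on the cyclopropanol: the Kulinkovich step gives the cis-1,2-disubstituted cyclopropanol as two diastereomers (both ring carbons inverted together); both converge in step 7, and compounds 10 and 11 are drawn as one of them.
Remark on temporary carbinol centres: the centres that are oxidised again later (carbinol carbon of 3–6, C9 of 8 and 10, C2 and C9 of 14–16) are drawn as the epimer expected to predominate; the other epimer is carried along.

Step 1
Reactants: 1 (R)-carvone; 2 methyllithium
Product: 3 (1R,5R)-1,2-dimethyl-5-(prop-1-en-2-yl)cyclohex-2-en-1-ol (hydroxyl cis to the isopropenyl group)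
Conditions: MeLi, Et2O, −78 °C; aq. NH4Cl
Reagents that add atoms: methyllithium (2), [Li]C
Why: 1,2-addition of the organolithium to the enone carbonyl, expected anti to the isopropenyl group, brings in the future C14; the carbinol centre is temporary and is lost in step 3.

Step 2
Reactants: 3
Product: 6 methyl 2-[(4R,6R)-6-hydroxy-6-methyl-4-(prop-1-en-2-yl)cyclohex-1-en-1-yl]acetate, via dilithio dianion 4 (not isolated), via hydroxy acid 5 (not isolated)
Conditions: n-BuLi (2.3 equiv), TMEDA, hexane–Et2O, 0 °C → rt; CO2, −78 °C; 1 M HCl to pH 3, 0 °C; Me3SiCHN2, PhMe–MeOH, 0 °C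
Reagents that add atoms: carbon dioxide, O=C=O; trimethylsilyldiazomethane, C[Si](C)(C)C=[N+]=[N-]
Why: alkoxide-directed allylic lithiation of a 2-methylallylic alcohol (dianion formation), carboxylation at the exocyclic terminus and diazoalkane esterification turn the carvone ring methyl into the C1–C2 acetate arm without touching a stereocentre.

Step 3
Reactants: 6
Product: 7 methyl 2-[(4S)-2-methyl-6-oxo-4-(prop-1-en-2-yl)cyclohex-1-en-1-yl]acetate
Conditions: pyridinium chlorochromate [C5H5NH][CrO3Cl], 4 Å molecular sieves, CH2Cl2, rt
Reagents that add atoms: none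
Why: Babler–Dauben oxidative 1,3-transposition (allylic shift of the chromate ester, then oxidation) moves the oxygen to C9 and leaves the C5=C10 enone with C14 on its β-carbon; C7 is untouched.

Step 4
Reactants: 7
Product: 8 methyl 2-[(4S,6S)-6-hydroxy-2-methyl-4-(prop-1-en-2-yl)cyclohex-1-en-1-yl]acetate (hydroxyl cis to the isopropenyl group)
Conditions: NaBH4, CeCl3·7H2O, MeOH, −20 °C
Reagents that add atoms: none
Why: Luche 1,2-reduction (axial hydride, anti to the isopropenyl group) masks the ketone as an allylic alcohol so that the ester is the only carbonyl in the next step; the C9 centre is lost again in step 6.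

Step 5
Reactants: 8; 9 n-propylmagnesium bromide
Product: 10 (1S,5S)-2-{[(1R,2S)-1-hydroxy-2-methylcyclopropyl]methyl}-3-methyl-5-(prop-1-en-2-yl)cyclohex-2-en-1-ol
Conditions: Ti(OiPr)4 (0.3 equiv), n-PrMgBr (4 equiv, slow addition), THF, 0 °C → rt; aq. NH4Cl
Reagents that add atoms: n-propylmagnesium bromide (9), CCC[Mg]Br
Why: Kulinkovich cyclopropanation of the ester (the free hydroxyl is carried as its magnesium alkoxide); the titanacyclopropane formed from two propyl groups adds twice to the ester carbon and places the methyl cis to the ring CH2 and trans to OH, as is usual for substituted Grignard reagents.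

Step 6
Reactants: 10
Product: 11 (5S)-2-{[(1R,2S)-1-hydroxy-2-methylcyclopropyl]methyl}-3-methyl-5-(prop-1-en-2-yl)cyclohex-2-en-1-one
Conditions: SO3·pyridine, DMSO, iPr2NEt, CH2Cl2, 0 °C
Reagents that add atoms: none
Why: Parikh–Doering oxidation takes the secondary allylic alcohol back to the enone, while the tertiary cyclopropanol has no carbinol hydrogen and meets neither acid nor a one-electron oxidant.

Step 7
Reactants: 11
Product: 12 (10βH)-eremophil-11-ene-2,9-dione (4β,5β-dimethyl, 7β-isopropenyl, cis-fused)
Conditions: [Ir(dF(CF3)ppy)2(5,5′-d(CF3)bpy)]PF6 (2 mol %), 2,4,6-collidine (0.5 equiv), degassed CH2Cl2 (0.01 M), 450 nm LEDs, rt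
Reagents that add atoms: none
Why: Proposed new method: the excited trivalent iridium complex and collidine remove an electron and the proton from the cyclopropanol O–H, the alkoxy radical opens at the more substituted C2–C4 bond to the secondary C4 radical β to the new C2 ketone, this nucleophilic radical adds to C5 (the β-carbon of the C9 enone), and the C10 α-keto radical is reduced by the divalent iridium complex and protonated by collidinium, so the step is a redox-neutral isomerisation. The closest known reaction type is the oxidative ring opening of cyclopropanols with intermolecular Giese addition of the β-keto radical to enones; new here is the intramolecular use on a tetrasubstituted enone with formation of a quaternary carbon, which the irreversible strain release and the six-membered transition state should pay for. Ring A closes 6-endo-trig (C4 onto C5 of the C10=C5 double bond whose C10 carries the tether); the 5-exo alternative at C10 is polarity-mismatched and would leave an unstabilised tertiary radical. C5 is set by axial attack on the half-chair of ring B anti to the equatorial C7 isopropenyl group (C14 ends cis to it), C4 by a chair-like transition state in which the C15 methyl points away from ring B (equatorial on ring A, cis to C14), and C10 by protonation anti to the axial C4–C5 bond, expected to give mainly the cis-fused 10β-H epimer. The step needs face selectivity at C5 and endo regioselectivity, which the carvone-derived C7 centre and the enone polarity secure; it needs no control at C10, because that centre is flattened in step 8 and set in step 11. High dilution and the absence of a fast hydrogen-atom donor keep the C4 radical alive until it cyclises.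

Step 8
Reactants: 12
Product: 13 eremophila-1(10),11-diene-2,9-dione
Conditions: IBX (1.3 equiv), 4-methoxypyridine N-oxide, DMSO, rt
Reagents that add atoms: none
Why: IBX dehydrogenation of a ketone through its enol; the C1–C10 bond lies between both carbonyl groups, so the enol of either ketone leads to the same ene-1,4-dione, and both C10 epimers of 12 converge.

Step 9
Reactants: 13
Product: 14 eremophila-1(10),11-diene-2β,9β-diol
Conditions: NaBH4 (3 equiv), CeCl3·7H2O, MeOH, −40 → 0 °C
Reagents that add atoms: none
Why: Luche 1,2-reduction of both enone carbonyls without conjugate reduction; hydride is expected from the α face, anti to the axial C14 methyl, and both new carbinol centres are oxidised again (steps 10 and 12).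

Step 10
Reactants: 14
Product: 15 9β-hydroxyeremophila-1(10),11-dien-2-one
Conditions: activated MnO2, CH2Cl2, rt
Reagents that add atoms: none
Why: allylic oxidation with MnO2 picks the unhindered pseudo-equatorial C2 alcohol, whose carbinol C–H is aligned with the alkene, over the crowded pseudo-axial C9 alcohol, and gives the enone in which C10 is the β-carbon.

Step 11
Reactants: 15
Product: 16 9β-hydroxy-(10αH)-eremophil-11-en-2-one
Conditions: Li, liquid NH3–THF, −78 °C; isoprene, then solid NH4Cl
Reagents that add atoms: none
Why: dissolving-metal (Birch-type) reduction of the enone, in which the C10 carbanion is protonated along the axis of the enolate π system (axially on ring A, anti to the axial C14 methyl), gives the trans ring fusion under kinetic stereoelectronic control although the cis isomer is the more stable one; the isolated isopropenyl group is not reduced and the C9 hydroxyl is carried as its lithium alkoxide.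

Step 12
Reactants: 16
Product: 17 (10αH)-eremophil-11-ene-2,9-dione
Conditions: Dess–Martin periodinane, NaHCO3, CH2Cl2, 0 °C
Reagents that add atoms: none
Why: Dess–Martin oxidation under buffered, non-enolising conditions returns the C9 ketone without disturbing the now trans C10–H.

Step 13
Reactants: 17
Product: 18 2α-hydroxy-(10αH)-eremophil-11-en-9-one
Conditions: LiBH(sec-Bu)3 (1.05 equiv), THF, −78 °C; pH 7 buffer
Reagents that add atoms: none
Why: the bulky borohydride reduces the unhindered C2 ketone faster than the α-branched C9 ketone and attacks equatorially, which gives the axial 2α-alcohol.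

Step 14
Reactants: 18
Product: 20 2α,8α-dihydroxy-(10αH)-eremophil-11-en-9-one, via dipotassium enolate 19 (not isolated)
Conditions: KN(SiMe3)2 (2.3 equiv), THF, −78 °C; 2-(phenylsulfonyl)-3-phenyloxaziridine, −78 °C; aq. NH4Cl
Reagents that add atoms: 2-(phenylsulfonyl)-3-phenyloxaziridine, O=S(=O)(c1ccccc1)N1OC1c1ccccc1
Why: kinetic deprotonation at the C8 methylene rather than the C10 methine, then Davis enolate hydroxylation on the α face, because the β face is covered by the axial C7 isopropenyl and C14 methyl groups, gives 8α-OH.

Step 15
Reactants: 20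
Product: 21 (10αH)-eremophil-11-ene-2α,8α,9α-triol
Conditions: Li, liquid NH3–THF, −78 °C; solid NH4Cl
Reagents that add atoms: none
Why: dissolving-metal reduction of the ketone gives the more stable equatorial 9α-alcohol (the axial 9β-alcohol would be syn-diaxial to C14 and the isopropenyl group), cis to the 8α-hydroxyl, which survives as its alkoxide; a hydride reagent would attack from the open α face and give the wrong epimer.

Step 16
Reactants: 21; 22 (E)-3-methylpent-2-enoic acid
Product: 25 2α,8α-dihydroxy-(10αH)-eremophil-11-en-9α-yl (E)-3-methylpent-2-enoate (the target), via acid chloride 23 (not isolated), via stannylene acetal 24 (not isolated)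
Conditions: 22, 1-chloro-N,N,2-trimethylprop-1-en-1-amine, CH2Cl2, 0 °C; separately 21, Bu2SnO, PhMe, reflux (water removed); then the acid chloride, PhMe, 0 °C → rt
Reagents that add atoms: (E)-3-methylpent-2-enoic acid (22), CC/C(C)=C/C(=O)O
Why: stannylene-acetal-directed monoacylation of a cis-1,2-diol, in which the dibutylstannylene forms on the 8α,9α-diol and activates its equatorial oxygen (O9) while the isolated axial 2α-OH stays free; the acid chloride is made under neutral conditions so that the (E)-double bond neither migrates nor isomerises.

**Compound list**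

1 | (R)-carvone | C=C(C)[C@@H]1CC=C(C)C(=O)C1 | starting material
2 | methyllithium | [Li]C | starting material
3 | (1R,5R)-1,2-dimethyl-5-(prop-1-en-2-yl)cyclohex-2-en-1-ol | C=C(C)[C@H]1C[C@@](C)(O)C(C)=CC1 | intermediate
4 | dilithio dianion of 3 (lithium alkoxide, 2-lithiomethyl) | C=C(C)[C@H]1C[C@@](C)(O[Li])C(C[Li])=CC1 | intermediate (not isolated)
5 | 2-[(4R,6R)-6-hydroxy-6-methyl-4-(prop-1-en-2-yl)cyclohex-1-en-1-yl]acetic acid | C=C(C)[C@H]1C[C@@](C)(O)C(CC(=O)O)=CC1 | intermediate (not isolated)
6 | methyl 2-[(4R,6R)-6-hydroxy-6-methyl-4-(prop-1-en-2-yl)cyclohex-1-en-1-yl]acetate | C=C(C)[C@H]1C[C@@](C)(O)C(CC(=O)OC)=CC1 | intermediate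
7 | methyl 2-[(4S)-2-methyl-6-oxo-4-(prop-1-en-2-yl)cyclohex-1-en-1-yl]acetate | C=C(C)[C@H]1CC(C)=C(CC(=O)OC)C(=O)C1 | intermediate
8 | methyl 2-[(4S,6S)-6-hydroxy-2-methyl-4-(prop-1-en-2-yl)cyclohex-1-en-1-yl]acetate | C=C(C)[C@H]1CC(C)=C(CC(=O)OC)[C@@H](O)C1 | intermediate
9 | n-propylmagnesium bromide | CCC[Mg]Br | starting material
10 | (1S,5S)-2-{[(1R,2S)-1-hydroxy-2-methylcyclopropyl]methyl}-3-methyl-5-(prop-1-en-2-yl)cyclohex-2-en-1-ol | C=C(C)[C@H]1CC(C)=C(C[C@]2(O)C[C@@H]2C)[C@@H](O)C1 | intermediate
11 | (5S)-2-{[(1R,2S)-1-hydroxy-2-methylcyclopropyl]methyl}-3-methyl-5-(prop-1-en-2-yl)cyclohex-2-en-1-one | C=C(C)[C@H]1CC(C)=C(C[C@]2(O)C[C@@H]2C)C(=O)C1 | intermediate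
12 | (10βH)-eremophil-11-ene-2,9-dione (cis-fused) | C=C(C)[C@H]1C[C@]2(C)[C@@H](C)CC(=O)C[C@@H]2C(=O)C1 | intermediate
13 | eremophila-1(10),11-diene-2,9-dione | C=C(C)[C@H]1C[C@]2(C)[C@@H](C)CC(=O)C=C2C(=O)C1 | intermediate
14 | eremophila-1(10),11-diene-2β,9β-diol | C=C(C)[C@H]1C[C@]2(C)[C@@H](C)C[C@@H](O)C=C2[C@@H](O)C1 | intermediate
15 | 9β-hydroxyeremophila-1(10),11-dien-2-one | C=C(C)[C@H]1C[C@]2(C)[C@@H](C)CC(=O)C=C2[C@@H](O)C1 | intermediate
16 | 9β-hydroxy-(10αH)-eremophil-11-en-2-one | C=C(C)[C@H]1C[C@]2(C)[C@@H](C)CC(=O)C[C@H]2[C@@H](O)C1 | intermediate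
17 | (10αH)-eremophil-11-ene-2,9-dione (trans-fused) | C=C(C)[C@H]1C[C@]2(C)[C@@H](C)CC(=O)C[C@H]2C(=O)C1 | intermediate
18 | 2α-hydroxy-(10αH)-eremophil-11-en-9-one | C=C(C)[C@H]1C[C@]2(C)[C@@H](C)C[C@H](O)C[C@H]2C(=O)C1 | intermediate
19 | dipotassium 2α-oxido-(10αH)-eremophila-8,11-dien-9-olate | C=C(C)[C@H]1C[C@]2(C)[C@@H](C)C[C@H]([O-])C[C@H]2C([O-])=C1.[K+].[K+] | intermediate (not isolated)
20 | 2α,8α-dihydroxy-(10αH)-eremophil-11-en-9-one | C=C(C)[C@H]1C[C@]2(C)[C@@H](C)C[C@H](O)C[C@H]2C(=O)[C@@H]1O | intermediate
21 | (10αH)-eremophil-11-ene-2α,8α,9α-triol | C=C(C)[C@H]1C[C@]2(C)[C@@H](C)C[C@H](O)C[C@H]2[C@H](O)[C@@H]1O | intermediate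
22 | (E)-3-methylpent-2-enoic acid | CC/C(C)=C/C(=O)O | starting material
23 | (E)-3-methylpent-2-enoyl chloride | CC/C(C)=C/C(=O)Cl | intermediate (not isolated)
24 | 8α,9α-O-dibutylstannylene acetal of 21 | C=C(C)[C@H]1C[C@]2(C)[C@@H](C)C[C@H](O)C[C@H]2[C@H](O[Sn](CCCC)(CCCC)O3)[C@@H]13 | intermediate (not isolated)
25 | 2α,8α-dihydroxy-(10αH)-eremophil-11-en-9α-yl (E)-3-methylpent-2-enoate | C=C(C)[C@H]1C[C@]2(C)[C@@H](C)C[C@H](O)C[C@H]2[C@H](OC(=O)/C=C(\C)CC)[C@@H]1O | target

**Step count and risks**

Total steps: 16. Longest linear sequence: 16 steps, from (R)-carvone (1).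

Steps most likely to fail:

1. Step 7 (Proposed new method). The open-chain C4 radical may be quenched by hydrogen abstraction before it reaches the hindered C5, or closure to the quaternary carbon may be too slow under photocatalytic turnover. The fallback keeps the C4–C5 disconnection but uses a stoichiometric radical precursor and a tin hydride chain, all known reaction types. It sets out from 11: FeCl3 in DMF at 0 °C opens the cyclopropanol oxidatively with chlorine transfer to the more substituted carbon and should give (5S)-2-(4-chloro-2-oxopentyl)-3-methyl-5-(prop-1-en-2-yl)cyclohex-2-en-1-one F1. Finkelstein exchange (NaI, acetone) gives (5S)-2-(4-iodo-2-oxopentyl)-3-methyl-5-(prop-1-en-2-yl)cyclohex-2-en-1-one F2. Slow addition of Bu3SnH with Et3B/air in benzene then generates the same C4 radical, which closes 6-endo onto the enone and is reduced at C10. The fallback comes back to the route at 12.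

2. Step 11. Protonation of the C10 carbanion may occur from the β face through a boat-like ring A (cis fusion), or the C9 oxygen may be lost by β-elimination from that carbanion.

3. Step 2. Lithiation may take place at the isopropenyl methyl instead of the ring methyl, or carboxylation may occur at the ring terminus of the allyl anion. The fallback replaces carbanion chemistry by allylic oxidation and carbonylation and sets out from 3. Riley oxidation (catalytic SeO2, t-BuOOH, CH2Cl2) at the E-methyl of the trisubstituted alkene gives (1R,5R)-2-(hydroxymethyl)-1-methyl-5-(prop-1-en-2-yl)cyclohex-2-en-1-ol F3. Methyl chloroformate and pyridine acylate the primary hydroxyl only, giving [(4R,6R)-6-hydroxy-6-methyl-4-(prop-1-en-2-yl)cyclohex-1-en-1-yl]methyl methyl carbonate F4. Palladium-catalysed decarboxylative methoxycarbonylation (Pd(OAc)2, PPh3, CO, MeOH, 50 °C) at the primary allyl terminus comes back to the route at 6.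

**Further compounds**

F1 | step 7 | (5S)-2-(4-chloro-2-oxopentyl)-3-methyl-5-(prop-1-en-2-yl)cyclohex-2-en-1-one (both epimers at the chlorinated carbon) | C=C(C)[C@H]1CC(C)=C(CC(=O)CC(C)Cl)C(=O)C1
F2 | step 7 | (5S)-2-(4-iodo-2-oxopentyl)-3-methyl-5-(prop-1-en-2-yl)cyclohex-2-en-1-one (both epimers at the iodinated carbon) | C=C(C)[C@H]1CC(C)=C(CC(=O)CC(C)I)C(=O)C1
F3 | step 2 | (1R,5R)-2-(hydroxymethyl)-1-methyl-5-(prop-1-en-2-yl)cyclohex-2-en-1-ol | C=C(C)[C@H]1C[C@@](C)(O)C(CO)=CC1
F4 | step 2 | [(4R,6R)-6-hydroxy-6-methyl-4-(prop-1-en-2-yl)cyclohex-1-en-1-yl]methyl methyl carbonate | C=C(C)[C@H]1C[C@@](C)(O)C(COC(=O)OC)=CC1
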